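**Assumption:** the target has no stereocentre (it is achiral), so there is no configuration to set. 3,5-Dibromo-2-fluorobenzaldehyde (9) and the other numbered starting materials are taken as purchasable; the route is a plan from known reaction types, not a tested procedure.

## Retrosynthetic overview

1. Target 12 ⇐ aldehyde 10: the ring A hydroxyl comes from a formyl group (Baeyer–Villiger oxidation, then formate cleavage).
2. 10 ⇐ phenol 8 + 3,5-dibromo-2-fluorobenzaldehyde 9: the A–O–B ether by SNAr.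
3. 8 ⇐ methyl ether 7 ⇐ phenol 2 + aryl(trimethoxyphenyl)iodonium salt 6: the B–O–C ether by metal-free O-arylation, then O-demethylation.
4. 2 ⇐ 5-bromo-2-methoxyphenol 1 (double bromination); 6 ⇐ 2,4-dibromo-1-iodobenzene 3 + 1,3,5-trimethoxybenzene 4.
5. No ring is built; the three benzene rings are bought and joined in the order B + C, then A.

## Route

Step 1
Reactants: 1 5-bromo-2-methoxyphenol
Product: 2 2,3,4-tribromo-6-methoxyphenol
Conditions: Br2 (2.1 equiv), AcOH, rt
Reagents that add atoms: bromine, BrBr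
Why: Electrophilic aromatic bromination in which the free OH is the strongest director, so the two bromines enter para and ortho to it while the position next to OMe stays free; no stereocentre is formed.

Step 2
Reactants: 3 2,4-dibromo-1-iodobenzene; 4 1,3,5-trimethoxybenzene
Product: 6 (2,4-dibromophenyl)(2,4,6-trimethoxyphenyl)iodonium tosylate, via hydroxy(tosyloxy)iodoarene 5 (not isolated)
Conditions: mCPBA, TsOH·H2O, MeCN, 77 °C; then 4, 77 °C; precipitate with Et2O
Reagents that add atoms: p-toluenesulfonic acid (used as monohydrate), Cc1ccc(cc1)S(=O)(=O)O; mCPBA, OOC(=O)c1cccc(Cl)c1 (its oxygen stays only in intermediate 5)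
Why: One-pot diaryliodonium synthesis: mCPBA oxidises the aryl iodide to a trivalent-iodine Koser-type species, which the very electron-rich trimethoxybenzene attacks by electrophilic aromatic substitution at iodine.

Step 3
Reactants: 2 2,3,4-tribromo-6-methoxyphenol; 6 (2,4-dibromophenyl)(2,4,6-trimethoxyphenyl)iodonium tosylate
Product: 7 1,2,3-tribromo-4-(2,4-dibromophenoxy)-5-methoxybenzene
Conditions: K2CO3, MeCN, 70 °C
Reagents that add atoms: none
Why: Metal-free O-arylation of a phenoxide by a diaryliodonium salt (ligand exchange, then ligand coupling), in which the electron-poor ortho-substituted dibromophenyl group is transferred, the trimethoxyphenyl group stays on iodine, and no C–Br bond is touched.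

Step 4
Reactants: 7 1,2,3-tribromo-4-(2,4-dibromophenoxy)-5-methoxybenzene
Product: 8 3,4,5-tribromo-2-(2,4-dibromophenoxy)phenol
Conditions: BBr3, CH2Cl2, −78 °C to rt; then H2O
Reagents that add atoms: none
Why: Lewis-acid aryl methyl ether cleavage (bromide attacks the methyl group of the boron-complexed ether by SN2), to which the diaryl ether and the aryl bromides are inert.

Step 5
Reactants: 8 3,4,5-tribromo-2-(2,4-dibromophenoxy)phenol; 9 3,5-dibromo-2-fluorobenzaldehyde
Product: 10 3,5-dibromo-2-[3,4,5-tribromo-2-(2,4-dibromophenoxy)phenoxy]benzaldehyde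
Conditions: K2CO3, DMA, 100 °C
Reagents that add atoms: none
Why: SNAr: the fluoride ortho to the formyl group (helped by the ortho and para bromines) is displaced by the phenoxide through a Meisenheimer complex, while the unactivated C–Br bonds do not react.

Step 6
Reactants: 10 3,5-dibromo-2-[3,4,5-tribromo-2-(2,4-dibromophenoxy)phenoxy]benzaldehyde
Product: 12 bromoiesol A, via aryl formate 11 (not isolated)
Conditions: mCPBA, CH2Cl2, 40 °C; then MeOH, cat. HCl, rt
Reagents that add atoms: mCPBA, OOC(=O)c1cccc(Cl)c1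
Why: Baeyer–Villiger (Dakin-type) oxidation in which the ortho-aryloxy-substituted aryl group migrates to give the aryl formate, which acid methanolysis cleaves to the phenol; the target is achiral, so no stereocentre is set.

## Compound list

1 | 5-bromo-2-methoxyphenol | COc1ccc(Br)cc1O | starting material
2 | 2,3,4-tribromo-6-methoxyphenol (4,5,6-tribromoguaiacol) | COc1cc(Br)c(Br)c(Br)c1O | intermediate
3 | 2,4-dibromo-1-iodobenzene | Brc1ccc(I)c(Br)c1 | starting material
4 | 1,3,5-trimethoxybenzene | COc1cc(OC)cc(OC)c1 | starting material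
5 | 2,4-dibromo-1-[hydroxy(tosyloxy)iodo]benzene | Cc1ccc(cc1)S(=O)(=O)OI(O)c1ccc(Br)cc1Br | intermediate (not isolated)
6 | (2,4-dibromophenyl)(2,4,6-trimethoxyphenyl)iodonium tosylate | COc1cc(OC)c([I+]c2ccc(Br)cc2Br)c(OC)c1.Cc1ccc(cc1)S(=O)(=O)[O-] | intermediate
7 | 1,2,3-tribromo-4-(2,4-dibromophenoxy)-5-methoxybenzene | COc1cc(Br)c(Br)c(Br)c1Oc1ccc(Br)cc1Br | intermediate
8 | 3,4,5-tribromo-2-(2,4-dibromophenoxy)phenol | Oc1cc(Br)c(Br)c(Br)c1Oc1ccc(Br)cc1Br | intermediate
9 | 3,5-dibromo-2-fluorobenzaldehyde | O=Cc1cc(Br)cc(Br)c1F | starting material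
10 | 3,5-dibromo-2-[3,4,5-tribromo-2-(2,4-dibromophenoxy)phenoxy]benzaldehyde | O=Cc1cc(Br)cc(Br)c1Oc1cc(Br)c(Br)c(Br)c1Oc1ccc(Br)cc1Br | intermediate
11 | 3,5-dibromo-2-[3,4,5-tribromo-2-(2,4-dibromophenoxy)phenoxy]phenyl formate | O=COc1cc(Br)cc(Br)c1Oc1cc(Br)c(Br)c(Br)c1Oc1ccc(Br)cc1Br | intermediate (not isolated)
12 | bromoiesol A, 3,5-dibromo-2-[3,4,5-tribromo-2-(2,4-dibromophenoxy)phenoxy]phenol | Oc1cc(Br)cc(Br)c1Oc1cc(Br)c(Br)c(Br)c1Oc1ccc(Br)cc1Br | target

## Summary

Total step count: 6.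
Longest linear sequence: 5 (steps 1, 3, 4, 5 and 6; step 2 is a one-step side branch).

## Steps most likely to fail, with fallbacks

1. Step 3 (O-arylation of a phenoxide that is both electron-poor and flanked by Br and OMe). The fallback sets out from 2 and comes back at 7. It replaces the iodonium chemistry by a nitro-activated SNAr and a Sandmeyer reaction. Phenol 2 and purchased 4-bromo-1-fluoro-2-nitrobenzene ([O-][N+](=O)c1cc(Br)ccc1F) with K2CO3 in DMF at 60 °C give 1,2,3-tribromo-4-(4-bromo-2-nitrophenoxy)-5-methoxybenzene F1. Fe powder and NH4Cl in EtOH/H2O at 70 °C reduce the nitro group without touching C–Br and give 5-bromo-2-(2,3,4-tribromo-6-methoxyphenoxy)aniline F2. NaNO2 in aqueous HBr/AcOH at 0 °C gives 5-bromo-2-(2,3,4-tribromo-6-methoxyphenoxy)benzenediazonium bromide F3, which CuBr in HBr at 60 °C converts to 7.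

2. Step 5 (SNAr between a weakly nucleophilic tribromophenoxide and a fluoride flanked by CHO and Br). The fallback sets out from 8 and comes back at 12, and it also bypasses step 6. It uses the much stronger nitro activation and turns the nitro group into the hydroxyl. Phenol 8 and purchased 1,5-dibromo-2-fluoro-3-nitrobenzene ([O-][N+](=O)c1cc(Br)cc(Br)c1F) with K2CO3 in DMF at 50 °C give 1,2,3-tribromo-5-(2,4-dibromo-6-nitrophenoxy)-4-(2,4-dibromophenoxy)benzene F4. Fe powder and NH4Cl in EtOH/H2O at 70 °C give 3,5-dibromo-2-[3,4,5-tribromo-2-(2,4-dibromophenoxy)phenoxy]aniline F5. NaNO2 in H2SO4/AcOH at 0 °C gives 3,5-dibromo-2-[3,4,5-tribromo-2-(2,4-dibromophenoxy)phenoxy]benzenediazonium hydrogensulfate F6, and hydroxydediazoniation with Cu2O and Cu(NO3)2 in water at rt gives 12.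

3. Step 6 (on the dibrominated ring, hydride migration to the carboxylic acid may compete with aryl migration). The fallback sets out from 10 and comes back at 12. It removes the competing hydride by making the methyl ketone, where only aryl or methyl can migrate. MeMgBr in THF at −78 °C adds to 10 to give racemic 1-{3,5-dibromo-2-[3,4,5-tribromo-2-(2,4-dibromophenoxy)phenoxy]phenyl}ethan-1-ol F7. Dess–Martin periodinane in CH2Cl2 gives 1-{3,5-dibromo-2-[3,4,5-tribromo-2-(2,4-dibromophenoxy)phenoxy]phenyl}ethan-1-one F8. Baeyer–Villiger oxidation with CF3CO3H (from trifluoroacetic anhydride and urea–hydrogen peroxide, Na2HPO4 buffer, CH2Cl2, 0 °C to rt) gives 3,5-dibromo-2-[3,4,5-tribromo-2-(2,4-dibromophenoxy)phenoxy]phenyl acetate F9, which MeOH with catalytic HCl cleaves to 12.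

## Further compounds

F1 | step 3 | 1,2,3-tribromo-4-(4-bromo-2-nitrophenoxy)-5-methoxybenzene | COc1cc(Br)c(Br)c(Br)c1Oc1ccc(Br)cc1[N+](=O)[O-]
F2 | step 3 | 5-bromo-2-(2,3,4-tribromo-6-methoxyphenoxy)aniline | COc1cc(Br)c(Br)c(Br)c1Oc1ccc(Br)cc1N
F3 | step 3 | 5-bromo-2-(2,3,4-tribromo-6-methoxyphenoxy)benzenediazonium bromide | COc1cc(Br)c(Br)c(Br)c1Oc1ccc(Br)cc1[N+]#N.[Br-]
F4 | step 5 | 1,2,3-tribromo-5-(2,4-dibromo-6-nitrophenoxy)-4-(2,4-dibromophenoxy)benzene | [O-][N+](=O)c1cc(Br)cc(Br)c1Oc1cc(Br)c(Br)c(Br)c1Oc1ccc(Br)cc1Br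
F5 | step 5 | 3,5-dibromo-2-[3,4,5-tribromo-2-(2,4-dibromophenoxy)phenoxy]aniline | Nc1cc(Br)cc(Br)c1Oc1cc(Br)c(Br)c(Br)c1Oc1ccc(Br)cc1Br
F6 | step 5 | 3,5-dibromo-2-[3,4,5-tribromo-2-(2,4-dibromophenoxy)phenoxy]benzenediazonium hydrogensulfate | N#[N+]c1cc(Br)cc(Br)c1Oc1cc(Br)c(Br)c(Br)c1Oc1ccc(Br)cc1Br.OS(=O)(=O)[O-]
F7 | step 6 | racemic 1-{3,5-dibromo-2-[3,4,5-tribromo-2-(2,4-dibromophenoxy)phenoxy]phenyl}ethan-1-ol | CC(O)c1cc(Br)cc(Br)c1Oc1cc(Br)c(Br)c(Br)c1Oc1ccc(Br)cc1Br
F8 | step 6 | 1-{3,5-dibromo-2-[3,4,5-tribromo-2-(2,4-dibromophenoxy)phenoxy]phenyl}ethan-1-one | CC(=O)c1cc(Br)cc(Br)c1Oc1cc(Br)c(Br)c(Br)c1Oc1ccc(Br)cc1Br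
F9 | step 6 | 3,5-dibromo-2-[3,4,5-tribromo-2-(2,4-dibromophenoxy)phenoxy]phenyl acetate | CC(=O)Oc1cc(Br)cc(Br)c1Oc1cc(Br)c(Br)c(Br)c1Oc1ccc(Br)cc1Br
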